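**Plan**

Lignan numbering is used: target lactone C2 = C9', C3 = C8', C4 = C8, C5 = C9; the carbinol carbon is C7' and the benzyl CH2 is C7.
Retrosynthesis: cut the lactone O1–C2 acyl bond and raise C5 (C9) back to a carboxyl esterified by the C7' oxygen; replace one benzylic C7–H by a C7–O bond to the C9' carboxyl; then cut C8–C8' and both benzylic C–O bonds at once, which leaves two molecules of ferulic acid.
Forward: C8–C8' and the two fused γ-lactone rings of a 3,7-dioxabicyclo[3.3.0]octane-4,8-dione arise together in step 1; the ring holding O–C7 is opened by hydrogenolysis (step 3), the ring holding O–C7' by hydride (step 6), and the lactone of the target is closed last from the new C9 hydroxyl onto the C9' carboxyl (step 7).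
Enabling feature: the target is an 8-8' dimer of two identical 4-hydroxy-3-methoxyphenyl C6–C3 units, its C7' oxygen sits para to a phenol, and C8, C8' and C7' have the relative configuration of C5, C1 and C2 of the cis-fused, exo,exo-2,6-diaryl dilactone that forms when ferulic acid is dimerised through its quinone methide.
Stereochemistry: the relative configuration comes from the cis ring fusion and convex-face aryl groups set in step 1 and is not touched afterwards; the absolute configuration comes from resolution of the lactone acid as its 1-phenylethylammonium salt (steps 4 and 5).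

Key step: step 1

Assumption: the route is written for the enantiomer of 1-phenylethylamine that gives the less soluble salt with the (2S,3S,4R) acid. Racemates are named and drawn as the enantiomer that is carried forward.

**Route**

Step 1
Reactants: 1 (E)-ferulic acid (two molecules)
Product: 3 rac-(1S,2S,5S,6S)-2,6-bis(4-hydroxy-3-methoxyphenyl)-3,7-dioxabicyclo[3.3.0]octane-4,8-dione (cis-fused; both aryl groups exo), via bis-quinone methide diacid 2 (not isolated)
Conditions: FeCl3·6H2O (excess), acetone–H2O, air, rt; EtOAc, cold aq. NaHCO3 wash; crystallisation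
Reagents that add atoms: none
Why: Trivalent iron oxidises the phenol of 1 by one electron to a phenoxyl radical with spin density at C8, two radicals join C8 to C8' to give the bis-quinone methide 2, and each carboxyl group then adds to the quinone methide carbon (C7 or C7') of the other half with rearomatisation. The closest known reaction type is the oxidative 8-8 dehydrodimerisation of 4-hydroxycinnamic acids to 2,6-diaryl-3,7-dioxabicyclo[3.3.0]octane-4,8-diones by FeCl3 or oxidase enzymes. Each of the two γ-lactone rings closes in a 5-exo-trig conjugate addition of a carboxyl oxygen to the exocyclic carbon of a para-quinone methide, the first ring holding C9, O, C7', C8', C8 and the second C9', O, C7, C8, C8'. The bridgehead centres C8 and C8' are defined because only the like-configured coupling product can close twice, and then only to the cis-fused bicycle, while C7 and C7' are set by each aryl group taking the convex face, which should be both the kinetically and the thermodynamically preferred placement. The step needs 8-8 regioselectivity over 8-5 and 8-O-4 coupling and the exo,exo diastereomer; the free para-phenol and the free conjugated acid of 1 secure this in practice because only the 8-8 adduct is trapped as a neutral, sparingly soluble dilactone that is freed from acidic dimers by bicarbonate wash and crystallisation. No enantiocontrol is expected, so 3 is racemic and the absolute configuration is introduced in steps 4 and 5.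

Step 2
Reactants: 3 rac-dilactone bisphenol
Product: 4 rac-(1S,2S,5S,6S)-2,6-bis[4-(tert-butyldimethylsilyloxy)-3-methoxyphenyl]-3,7-dioxabicyclo[3.3.0]octane-4,8-dione
Conditions: TBSCl (2.5 equiv), imidazole (5 equiv), DMF, 0 °C to rt
Reagents that add atoms: tert-butyldimethylsilyl chloride (TBSCl), CC(C)(C)[Si](C)(C)Cl
Why: Silylation of phenols with a silyl chloride and imidazole is standard, imidazole is too weak a base to remove the C8 hydrogen and open the bicycle by E1cB, and masking both phenols rules out later loss of the benzylic acyloxy group through a quinone methide, with no stereocentre affected.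

Step 3
Reactants: 4 rac-bis-silyl dilactone
Product: 5 rac-(2S,3S,4R)-2-[4-(tert-butyldimethylsilyloxy)-3-methoxyphenyl]-4-{[4-(tert-butyldimethylsilyloxy)-3-methoxyphenyl]methyl}-5-oxotetrahydrofuran-3-carboxylic acid (2,3-trans; 3,4-cis)
Conditions: H2 (1 atm), 10% Pd/C, EtOAc, rt, stopped after uptake of about half an equivalent of H2; SiO2 chromatography, recovered 4 recycled
Reagents that add atoms: none
Why: Palladium-catalysed hydrogenolysis of a benzylic ester C–O bond (here a γ-aryl-γ-lactone activated by the para-silyloxy arene) turns O–C7 into CH2 and frees the C9' acid; the two benzylic C–O bonds of 4 are homotopic, so there is no regiochemical choice, only the C7 centre is lost while C8, C8' and C7' stay as set, and partial conversion under neutral conditions limits the second cleavage.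

Step 4
Reactants: 5 rac-lactone acid
Product: 6 1-phenylethylammonium (2S,3S,4R)-2-[4-(tert-butyldimethylsilyloxy)-3-methoxyphenyl]-4-{[4-(tert-butyldimethylsilyloxy)-3-methoxyphenyl]methyl}-5-oxotetrahydrofuran-3-carboxylate (single diastereomeric salt)
Conditions: 1-phenylethylamine (0.5 equiv; enantiomer chosen to crystallise with the (2S,3S,4R) acid), EtOAc–heptane, rt then 0 °C; salt recrystallised to constant rotation
Reagents that add atoms: 1-phenylethylamine, CC(N)c1ccccc1
Why: Classical resolution through diastereomeric ammonium salts is well established for 5-oxotetrahydrofuran-3-carboxylic (paraconic) acids, no stereocentre is formed, the amine is too weak a base to epimerise C8 or C8', and an X-ray structure of the salt should give the absolute configuration against the known centre of the amine.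

Step 5
Reactants: 6 diastereomerically pure ammonium salt
Product: 7 (2S,3S,4R)-2-[4-(tert-butyldimethylsilyloxy)-3-methoxyphenyl]-4-{[4-(tert-butyldimethylsilyloxy)-3-methoxyphenyl]methyl}-5-oxotetrahydrofuran-3-carboxylic acid (single enantiomer)
Conditions: 0.5 M aq. HCl, EtOAc, 0 °C
Reagents that add atoms: none
Why: Protonation of the carboxylate in a cold two-phase system (salt breaking) returns the free acid to the organic layer and the amine to the water layer without touching the lactone, the aryl silyl ethers or any stereocentre.

Step 6
Reactants: 7 (2S,3S,4R)-lactone acid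
Product: 9 (2S,3R)-2-{(S)-[4-(tert-butyldimethylsilyloxy)-3-methoxyphenyl](hydroxy)methyl}-4-[4-(tert-butyldimethylsilyloxy)-3-methoxyphenyl]-3-(hydroxymethyl)butanoic acid, via lithium carboxylate 8 (not isolated)
Conditions: LiOtBu (1.0 equiv), THF, −20 °C; then LiBH4 (2.5 equiv), 0 °C to rt; AcOH–H2O to pH 4–5 at 0 °C, EtOAc extraction; crude 9 used at once
Reagents that add atoms: none
Why: This is the chemoselective borohydride reduction of an ester beside a carboxylate that is used to turn succinic half-esters into β-substituted γ-butyrolactones: LiBH4 reduces the lactone carbonyl C9 to CH2OH by acyl C–O cleavage while the preformed lithium carboxylate C9' is inert, so the C7'–O bond and the three stereocentres are retained.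

Step 7
Reactants: 9 dihydroxy acid
Product: 10 (3S,4R)-3-{(S)-[4-(tert-butyldimethylsilyloxy)-3-methoxyphenyl](hydroxy)methyl}-4-{[4-(tert-butyldimethylsilyloxy)-3-methoxyphenyl]methyl}oxolan-2-one
Conditions: EDC·HCl (1.2 equiv), DMAP (0.1 equiv), CH2Cl2, 0 °C
Reagents that add atoms: none
Why: In this carbodiimide lactonisation the activated C9' acid is captured by the primary C9 hydroxyl in a 5-exo-trig closure, the only γ-lactone possible because the C7' hydroxyl could only give a β-lactone, and the neutral conditions keep the electron-rich benzylic carbinol from ionising, with no stereocentre involved.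

Step 8
Reactants: 10 bis-silyl ether of the target
Product: 11 (3S,4R)-3-[(S)-hydroxy(4-hydroxy-3-methoxyphenyl)methyl]-4-[(4-hydroxy-3-methoxyphenyl)methyl]oxolan-2-one (CNP0288801.2)
Conditions: Bu4NF (2.2 equiv), AcOH (3 equiv), THF, 0 °C; pH 7 phosphate buffer work-up
Reagents that add atoms: none
Why: Fluoride cleavage of aryl silyl ethers is fast, and buffering with acetic acid keeps any phenoxide from persisting, so that neither a quinone methide at C7' nor retro-aldol cleavage or epimerisation of the β-hydroxy lactone should occur.

**Compound list**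

1 | (E)-ferulic acid, (E)-3-(4-hydroxy-3-methoxyphenyl)prop-2-enoic acid | COc1cc(/C=C/C(=O)O)ccc1O | starting material
2 | rac-(2R,3R)-2,3-bis[(3-methoxy-4-oxocyclohexa-2,5-dien-1-ylidene)methyl]butanedioic acid (8-8 bis-quinone methide; exocyclic double-bond geometry not defined) | OC(=O)[C@H](C=C1C=CC(=O)C(OC)=C1)[C@@H](C=C1C=CC(=O)C(OC)=C1)C(=O)O | intermediate
3 | rac-(1S,2S,5S,6S)-2,6-bis(4-hydroxy-3-methoxyphenyl)-3,7-dioxabicyclo[3.3.0]octane-4,8-dione, cis-fused, aryl groups exo | O=C1O[C@H](c3ccc(O)c(OC)c3)[C@@H]2[C@H]1[C@@H](c1ccc(O)c(OC)c1)OC2=O | intermediate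
4 | rac-(1S,2S,5S,6S)-2,6-bis[4-(tert-butyldimethylsilyloxy)-3-methoxyphenyl]-3,7-dioxabicyclo[3.3.0]octane-4,8-dione | O=C1O[C@H](c3ccc(O[Si](C)(C)C(C)(C)C)c(OC)c3)[C@@H]2[C@H]1[C@@H](c1ccc(O[Si](C)(C)C(C)(C)C)c(OC)c1)OC2=O | intermediate
5 | rac-(2S,3S,4R)-2-[4-(tert-butyldimethylsilyloxy)-3-methoxyphenyl]-4-{[4-(tert-butyldimethylsilyloxy)-3-methoxyphenyl]methyl}-5-oxotetrahydrofuran-3-carboxylic acid | O=C1O[C@H](c2ccc(O[Si](C)(C)C(C)(C)C)c(OC)c2)[C@@H](C(=O)O)[C@H]1Cc1ccc(O[Si](C)(C)C(C)(C)C)c(OC)c1 | intermediate
6 | 1-phenylethylammonium salt of the (2S,3S,4R) acid (one enantiomer of the amine, drawn here and in step 4 without its configuration) | CC([NH3+])c1ccccc1.O=C1O[C@H](c2ccc(O[Si](C)(C)C(C)(C)C)c(OC)c2)[C@@H](C(=O)[O-])[C@H]1Cc1ccc(O[Si](C)(C)C(C)(C)C)c(OC)c1 | intermediate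
7 | (2S,3S,4R)-2-[4-(tert-butyldimethylsilyloxy)-3-methoxyphenyl]-4-{[4-(tert-butyldimethylsilyloxy)-3-methoxyphenyl]methyl}-5-oxotetrahydrofuran-3-carboxylic acid, single enantiomer | O=C1O[C@H](c2ccc(O[Si](C)(C)C(C)(C)C)c(OC)c2)[C@@H](C(=O)O)[C@H]1Cc1ccc(O[Si](C)(C)C(C)(C)C)c(OC)c1 | intermediate
8 | lithium carboxylate of 7 | [Li+].O=C1O[C@H](c2ccc(O[Si](C)(C)C(C)(C)C)c(OC)c2)[C@@H](C(=O)[O-])[C@H]1Cc1ccc(O[Si](C)(C)C(C)(C)C)c(OC)c1 | intermediate
9 | (2S,3R)-2-{(S)-[4-(tert-butyldimethylsilyloxy)-3-methoxyphenyl](hydroxy)methyl}-4-[4-(tert-butyldimethylsilyloxy)-3-methoxyphenyl]-3-(hydroxymethyl)butanoic acid | COc1cc(C[C@@H](CO)[C@H](C(=O)O)[C@H](O)c2ccc(O[Si](C)(C)C(C)(C)C)c(OC)c2)ccc1O[Si](C)(C)C(C)(C)C | intermediate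
10 | (3S,4R)-3-{(S)-[4-(tert-butyldimethylsilyloxy)-3-methoxyphenyl](hydroxy)methyl}-4-{[4-(tert-butyldimethylsilyloxy)-3-methoxyphenyl]methyl}oxolan-2-one | COc1cc(C[C@H]2COC(=O)[C@@H]2[C@H](O)c2ccc(O[Si](C)(C)C(C)(C)C)c(OC)c2)ccc1O[Si](C)(C)C(C)(C)C | intermediate
11 | (3S,4R)-3-[(S)-hydroxy(4-hydroxy-3-methoxyphenyl)methyl]-4-[(4-hydroxy-3-methoxyphenyl)methyl]oxolan-2-one, CNP0288801.2 | COc1cc(C[C@H]2COC(=O)[C@@H]2[C@H](O)c2ccc(O)c(OC)c2)ccc1O | target

**Step count and risks**

Total step count: 8. Longest linear sequence: 8 steps (fully linear from ferulic acid).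

Steps most likely to fail:

Step 3. The hydrogenolysis may not distinguish the first benzylic C–O bond from the second, so that over-reduction to the doubly opened diacid and a large recycle stream erode the throughput, or the cleavage may be sluggish under neutral conditions. The fallback sets out from 4 and breaks the symmetry by elimination instead of reduction. One equivalent of DBU in THF at 0 °C removes the C8 hydrogen and expels the C9' carboxylate from C7 (E1cB), which should give the racemic (2S,3S)-2-aryl-4-[(E)-arylmethylidene]-5-oxotetrahydrofuran-3-carboxylic acid F1. This opening stops by itself after one ring, because the remaining α-hydrogen at C8' then sits beside a carboxylate anion. Hydrogenation of the conjugated C7=C8 double bond over Rh/Al2O3 in EtOAc, a catalyst with little tendency to cleave benzylic C–O bonds, should deliver hydrogen to the face opposite the C8' carboxyl group and so return to the 3,4-cis acid 5.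

Step 6. The hindered lactone carbonyl may be reduced only slowly, and long exposure to borohydride and alkoxide could epimerise C8 or strip an aryl silyl group. The fallback sets out from 7, again as its lithium carboxylate 8, and reduces in two separate stages at lower temperature. i-Bu2AlH in CH2Cl2 at −78 °C takes the lactone only to the lactol level, giving (2S,3S,4R)-2-aryl-4-(arylmethyl)-5-hydroxytetrahydrofuran-3-carboxylic acid F2 as a mixture of anomers in equilibrium with the open hydroxy aldehyde. NaBH4 in THF–EtOH at 0 °C then reduces the aldehyde form, the carboxylate being inert to this reagent, and buffered work-up at pH 4–5 comes back to the route at 9.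

Step 4. The diastereomeric salts may fail to crystallise or may co-crystallise, so that the enantiomers are not separated. The fallback sets out from racemic 4 and separates the enantiomers of this neutral, C2-symmetric compound by preparative chromatography on a polysaccharide chiral stationary phase. The (1S,2S,5S,6S)-enantiomer of the bis-silyl dilactone F3 is then hydrogenolysed exactly as in step 3 and comes back to the route at 7, so that 5 and 6 are bypassed. The absolute configuration would then be assigned by X-ray diffraction with the silicon atoms as anomalous scatterers, or by taking a sample through to 11 and comparing the sign of its rotation.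

**Further compounds**

F1 | step 3 | rac-(2S,3S)-2-[4-(tert-butyldimethylsilyloxy)-3-methoxyphenyl]-4-{(E)-[4-(tert-butyldimethylsilyloxy)-3-methoxyphenyl]methylidene}-5-oxotetrahydrofuran-3-carboxylic acid | O=C1O[C@H](c2ccc(O[Si](C)(C)C(C)(C)C)c(OC)c2)[C@@H](C(=O)O)/C1=C\c1ccc(O[Si](C)(C)C(C)(C)C)c(OC)c1
F2 | step 6 | (2S,3S,4R)-2-[4-(tert-butyldimethylsilyloxy)-3-methoxyphenyl]-4-{[4-(tert-butyldimethylsilyloxy)-3-methoxyphenyl]methyl}-5-hydroxytetrahydrofuran-3-carboxylic acid (lactol, both C5 epimers) | OC1O[C@H](c2ccc(O[Si](C)(C)C(C)(C)C)c(OC)c2)[C@@H](C(=O)O)[C@H]1Cc1ccc(O[Si](C)(C)C(C)(C)C)c(OC)c1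
F3 | step 4 | (1S,2S,5S,6S)-2,6-bis[4-(tert-butyldimethylsilyloxy)-3-methoxyphenyl]-3,7-dioxabicyclo[3.3.0]octane-4,8-dione, single enantiomer of 4 | O=C1O[C@H](c3ccc(O[Si](C)(C)C(C)(C)C)c(OC)c3)[C@@H]2[C@H]1[C@@H](c1ccc(O[Si](C)(C)C(C)(C)C)c(OC)c1)OC2=O
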